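**Plan**
Cuts (side chain numbered C1'–C11' outward from pyranone C6): first the mid-chain C5'–C6' CH2–CH2 bond. In the pyranone half the cuts are the O–CH3 bond at C2, ring O1–C2, C5–C6 and C3–C4. In the other half they are the acetate O–acyl bond and C8'–C9'.
Enabling feature: C1'–C9' is an unbranched, heteroatom-free run of nine CH2 groups, so after the cut C5' and C6' are plain primary termini. C6' lies four carbons from the C10' acetoxy stereocentre, C5' ends a five-carbon arm on the 4H-pyran-4-one ring, and the only other C=C bonds (ring C2=C3, C5=C6) are tetrasubstituted.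
Event: both termini start as the =CH2 ends of two ω-olefins, so they have like polarity. C6' is converted into a primary iodide (radical precursor) and C5' is metalated in situ by Ni–H. A Ni-catalysed reductive hydroalkylation joins the two complete halves and should give the target directly, with the iodine lost in the event itself.
Forward: two butanoate units (Claisen) and hex-5-enoate (dianion acylation) give the triketide. Lactonisation closes the only ring and O-methylation gives the α-methoxy-γ-pyranone. The second half arises by epoxide opening/acetylation, radical HBr addition and halide exchange, and the chain is joined last.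
Stereochemistry: the single (S) centre C10' comes from (S)-propylene oxide, and its C–O bond is never broken.

Key step: step 8

Remark: 2 and 5 are used as mixtures of stereoisomers and keto/enol tautomers, because their sp3 carbons become ring sp2 carbons in 6.

Step 1
Reactants: 1 methyl butanoate (two molecules)
Product: 2 methyl 2-ethyl-3-oxohexanoate
Conditions: NaH (0.6 equiv), MeOH (cat.), THF, reflux; then 1 M HCl, 0 °C
Reagents that add atoms: none
Why: Claisen self-condensation of an enolisable ester, driven to completion by deprotonation of the acidic C2–H that the β-keto ester still carries; the C2 centre is of no consequence.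

Step 2
Reactants: 2 methyl 2-ethyl-3-oxohexanoate (2 equiv), 3 methyl hex-5-enoate
Product: 5 methyl 2,4-diethyl-3,5-dioxodec-9-enoate, via dilithium dienolate 4 (not isolated)
Conditions: LDA (4.2 equiv), THF, −78 → 0 °C; then 3, −78 → 0 °C; 1 M HCl
Reagents that add atoms: none
Why: γ-Acylation of a β-keto ester dianion (Claisen type), in which the more basic C4 terminus of 4 attacks the ester carbonyl of 3 and the excess dianion takes up the acidic proton of the triketide formed.

Step 3
Reactants: 5 methyl 2,4-diethyl-3,5-dioxodec-9-enoate
Product: 6 3,5-diethyl-4-hydroxy-6-(pent-4-en-1-yl)-2H-pyran-2-one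
Conditions: DBU (1.2 equiv), toluene, 80 °C; 1 M HCl wash
Reagents that add atoms: none
Why: Base-induced lactonisation of a 3,5-dioxo ester, in which the C5 enolate oxygen adds to the methyl ester (6-exo-trig), methoxide leaves and tautomerisation gives the 4-hydroxy-2-pyranone with loss of both sp3 centres.

Step 4
Reactants: 6 3,5-diethyl-4-hydroxy-6-(pent-4-en-1-yl)-2H-pyran-2-one
Product: 8 3,5-diethyl-2-methoxy-6-(pent-4-en-1-yl)-4H-pyran-4-one, via hydroxypyrylium triflate 7 (not isolated)
Conditions: MeOTf (1.3 equiv), CH2Cl2, 0 °C → rt; then sat. aq. NaHCO3
Reagents that add atoms: methyl trifluoromethanesulfonate COS(=O)(=O)C(F)(F)F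
Why: Base-free O-methylation of a 4-hydroxy-2-pyranone with a hard methylating agent should occur at the most Lewis-basic site, the lactone carbonyl oxygen, to give pyrylium salt 7, and loss of its O–H proton on work-up gives the α-methoxy-γ-pyranone rather than the 4-methoxy-α-pyranone; the unactivated olefin is inert.

Step 5
Reactants: 9 (S)-2-methyloxirane ((S)-propylene oxide), 10 allylmagnesium bromide
Product: 12 (2S)-hex-5-en-2-yl acetate, via bromomagnesium alkoxide 11 (not isolated)
Conditions: CuI (10 mol %), THF, −30 → 0 °C; then Ac2O (2 equiv), DMAP (cat.), 0 °C → rt; cold 1 M HCl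
Reagents that add atoms: acetic anhydride CC(=O)OC(C)=O
Why: Cu-catalysed SN2 opening of a terminal epoxide by a Grignard reagent at the unsubstituted carbon leaves the C–O bond of the stereocentre untouched (S retained), and acetylating alkoxide 11 in the same flask avoids isolating the volatile alcohol.

Step 6
Reactants: 12 (2S)-hex-5-en-2-yl acetate
Product: 13 (2S)-6-bromohexan-2-yl acetate
Conditions: HBr (sat. soln in toluene), AIBN (10 mol %), air, 0 °C
Reagents that add atoms: hydrogen bromide Br
Why: Radical-chain anti-Markovnikov hydrobromination, in which Br• adds to the terminal carbon and the secondary radical abstracts H from HBr, while the non-polar solvent and low temperature suppress ionic addition and spare the acetate and the stereocentre.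

Step 7
Reactants: 13 (2S)-6-bromohexan-2-yl acetate
Product: 14 (2S)-6-iodohexan-2-yl acetate
Conditions: NaI (3 equiv), acetone, reflux
Reagents that add atoms: sodium iodide [Na+].[I-]
Why: Finkelstein reaction, an SN2 halide exchange at the primary carbon driven by precipitation of NaBr and remote from the stereocentre.

Step 8
Reactants: 8 3,5-diethyl-2-methoxy-6-(pent-4-en-1-yl)-4H-pyran-4-one, 14 (2S)-6-iodohexan-2-yl acetate (1.5 equiv)
Product: 15 (2S)-11-(3,5-diethyl-6-methoxy-4-oxo-4H-pyran-2-yl)undecan-2-yl acetate
Conditions: NiBr2·diglyme (10 mol %), 4,4'-di-tert-butyl-2,2'-bipyridine (12 mol %), (EtO)2MeSiH (2.5 equiv), Na2CO3 (2.5 equiv), DMA, 30 °C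
Reagents that add atoms: none
Why: A bipyridine-ligated Ni–H, formed from the Ni(II) salt, the silane and carbonate, inserts the monosubstituted C4'=C5' olefin of 8 in the anti-Markovnikov sense and so places nickel on C5', while low-valent nickel abstracts iodine from 14 to release the primary C6' radical; capture of that radical gives a dialkylnickel(III) species that forms the C5'–C6' bond by reductive elimination. The closest known reaction type is the Ni–H-catalysed reductive anti-Markovnikov hydroalkylation of unactivated terminal alkenes with primary alkyl iodides, which tolerates esters, ketones and heteroaromatic rings. No ring is closed and no stereocentre is created: the (S) centre C10' comes in with 14, lies four carbons from the radical site, and neither its C–O bond nor its unactivated C–H bond takes part. Cross-selectivity over homodimerisation, which a coupling of two halides or two acids could reach only statistically, is secured because the two like termini enter the cycle through different elementary steps, hydrometalation for C5' and halogen abstraction for C6'. Linear regioselectivity rests on the preference of the hindered bipyridine–nickel centre for the primary alkyl, and chemoselectivity on the fact that the remaining C=C bonds (ring C2=C3 and C5=C6) are tetrasubstituted, oxygen-substituted parts of the cross-conjugated pyranone and should not insert into Ni–H.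

**Compound list**
1 | methyl butanoate | CCCC(=O)OC | starting material
2 | methyl 2-ethyl-3-oxohexanoate (racemic) | CCCC(=O)C(CC)C(=O)OC | intermediate
3 | methyl hex-5-enoate | C=CCCCC(=O)OC | starting material
4 | dilithium dienolate (1,3-dianion) of 2 | [Li+].[Li+].CCC=C([O-])C(CC)=C([O-])OC | intermediate
5 | methyl 2,4-diethyl-3,5-dioxodec-9-enoate (stereoisomer and tautomer mixture) | C=CCCCC(=O)C(CC)C(=O)C(CC)C(=O)OC | intermediate
6 | 3,5-diethyl-4-hydroxy-6-(pent-4-en-1-yl)-2H-pyran-2-one | C=CCCCc1oc(=O)c(CC)c(O)c1CC | intermediate
7 | 3,5-diethyl-4-hydroxy-2-methoxy-6-(pent-4-en-1-yl)pyrylium trifluoromethanesulfonate | C=CCCCc1[o+]c(OC)c(CC)c(O)c1CC.[O-]S(=O)(=O)C(F)(F)F | intermediate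
8 | 3,5-diethyl-2-methoxy-6-(pent-4-en-1-yl)-4H-pyran-4-one | C=CCCCc1oc(OC)c(CC)c(=O)c1CC | intermediate
9 | (S)-2-methyloxirane ((S)-propylene oxide) | C[C@H]1CO1 | starting material
10 | allylmagnesium bromide | C=CC[Mg]Br | starting material
11 | bromomagnesium (2S)-hex-5-en-2-olate | C=CCC[C@H](C)O[Mg]Br | intermediate
12 | (2S)-hex-5-en-2-yl acetate | C=CCC[C@H](C)OC(C)=O | intermediate
13 | (2S)-6-bromohexan-2-yl acetate | BrCCCC[C@H](C)OC(C)=O | intermediate
14 | (2S)-6-iodohexan-2-yl acetate | ICCCC[C@H](C)OC(C)=O | intermediate
15 | (2S)-11-(3,5-diethyl-6-methoxy-4-oxo-4H-pyran-2-yl)undecan-2-yl acetate | CCc1c(CCCCCCCCC[C@H](C)OC(C)=O)oc(OC)c(CC)c1=O | target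

Total step count: 8. Longest linear sequence: 5 (steps 1, 2, 3, 4, 8).

**Steps most likely to fail**

Step 8. Ni–H chain walking along the pentenyl arm, hydrodeiodination or homodimerisation of the iodide, or binding of the catalyst by the Lewis-basic pyranone carbonyl may outrun the cross-coupling. The fallback makes the same bond by a two-electron route. It sets out from 8 and 13 and comes back at 15. Hydroboration of the terminal olefin of 8 with 9-BBN-H (THF, rt) gives 9-[5-(3,5-diethyl-6-methoxy-4-oxo-4H-pyran-2-yl)pentyl]-9-borabicyclo[3.3.1]nonane F1. This is coupled in the same flask with bromide 13 in an alkyl–alkyl Suzuki–Miyaura reaction (Pd(OAc)2, PCy3, K3PO4·H2O, THF, rt) to give 15.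

Step 2. Proton transfer from the enolisable ester to the dianion, quenching of the dianion by the more acidic triketide, and O-acylation may erode the C-acylation. The fallback replaces acylation by addition and oxidation. It sets out from 2 (through 4) and comes back at 5. Aldol addition of 4 to hex-5-enal (C=CCCCC=O; THF, −78 °C) gives methyl 2,4-diethyl-5-hydroxy-3-oxodec-9-enoate F2. Oxidation with Dess–Martin periodinane (CH2Cl2, rt) then gives 5.

Step 6. Ionic Markovnikov addition may compete with the radical chain, and prolonged contact with HBr may cause acidolysis of the secondary acetate. The fallback uses a polar, acid-free sequence. It sets out from 12 and comes back at 14, so that 13 and step 7 are bypassed. Hydroboration with 9-BBN-H (THF, rt) gives (2S)-6-(9-borabicyclo[3.3.1]nonan-9-yl)hexan-2-yl acetate F3. Mild oxidation (NaBO3·4H2O, THF/H2O, rt) gives (2S)-6-hydroxyhexan-2-yl acetate F4. An Appel iodination (I2, PPh3, imidazole, CH2Cl2, 0 °C) then gives 14.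

**Further compounds**
F1 | step 8 | 9-[5-(3,5-diethyl-6-methoxy-4-oxo-4H-pyran-2-yl)pentyl]-9-borabicyclo[3.3.1]nonane | CCc1c(CCCCCB2C3CCCC2CCC3)oc(OC)c(CC)c1=O
F2 | step 2 | methyl 2,4-diethyl-5-hydroxy-3-oxodec-9-enoate (diastereomer mixture) | C=CCCCC(O)C(CC)C(=O)C(CC)C(=O)OC
F3 | step 6 | (2S)-6-(9-borabicyclo[3.3.1]nonan-9-yl)hexan-2-yl acetate | C1CC2CCCC(C1)B2CCCC[C@H](C)OC(C)=O
F4 | step 6 | (2S)-6-hydroxyhexan-2-yl acetate | OCCCC[C@H](C)OC(C)=O
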